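**Retrosynthetic overview**
- Feature: C1 lies between three carbonyls (C8, C7 and the isobutyryl carbonyl C9). Before ring closure it is therefore the enolisable carbon of a 2-acylcyclohexanone (ring C1–C2–C3–C4–C5–C8), and C7 can arrive as the aldehyde carbon of a glyoxaloyl arm on C5.
- Target 26 ⇒ ynone 25 (Lindlar) ⇒ bicyclic ketol 17, by exo formyl-anion addition at C6, acetylide addition, and oxidation of C7 and C1'.
- 17 ⇒ glyoxal 16 by intramolecular aldol C1–C7, closing the five-membered ring C1–C7–C6–C5–C8. 16 is released by oxidation of the primary ketol 15 and not by hydrolysis of an alpha-keto acetal, whose ionisation would need acid that attacks the prenyl groups first.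
- 15 ⇒ enone 6 (C5 prenylation, C5 aldol trans to the C3 prenyl group, conjugate methylation with isobutyraldehyde trapping at C1) ⇒ 1 + 2 (organocatalytic Michael/aldol condensation sets C3).
- Ring order: six-membered carbocycle in step 1, five-membered ring in step 10.

Key step: step 10

Remark: the locants of the target bicyclo[3.2.1]octane (C1–C8, side chain C1'–C4', isobutyryl carbonyl C9) are used in the text for every intermediate, and the target is taken as the open-chain Z hydroxy enone as drawn.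

**Route**

Step 1
Reactants: 1 5-methylhex-4-enal; 2 but-3-en-2-one
Product: 4 (S)-4-(3-methylbut-2-enyl)cyclohex-2-en-1-one, via keto aldehyde 3 (not isolated)
Conditions: (S)-2-[methoxy(diphenyl)methyl]pyrrolidine (5 mol%), ethyl 3,4-dihydroxybenzoate (20 mol%), neat, 4 °C; then LiOH (10 mol%), iPrOH, 25 °C
Reagents that add atoms: none
Why: Enamine-catalysed Michael addition, in which the E-enamine is attacked on the face remote from the methoxydiphenylmethyl group and so sets C3 as (S) in 3, is followed by base-mediated intramolecular aldol condensation of the methyl ketone onto the aldehyde, which closes the cyclohexenone without touching the stereocentre.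

Step 2
Reactants: 4 (S)-4-(3-methylbut-2-enyl)cyclohex-2-en-1-one
Product: 5 trimethyl{[3-methyl-4-(3-methylbut-2-enyl)cyclohex-1-en-1-yl]oxy}silane (prenyl-bearing carbon as in 4; both epimers at the methyl-bearing carbon)
Conditions: Me2CuLi (from MeLi, CuI), TMSCl, THF, −78 °C
Reagents that add atoms: lithium dimethylcuprate, [Li+].C[Cu-]C; chlorotrimethylsilane, C[Si](C)(C)Cl
Why: TMSCl-accelerated cuprate conjugate addition delivers the first C2 methyl (expected mainly trans to the C3 prenyl group, a configuration erased in step 3) and traps the enolate regiospecifically as the C1=C8 silyl enol ether.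

Step 3
Reactants: 5 trimethyl{[3-methyl-4-(3-methylbut-2-enyl)cyclohex-1-en-1-yl]oxy}silane
Product: 6 (S)-3-methyl-4-(3-methylbut-2-enyl)cyclohex-2-en-1-one
Conditions: Pd(OAc)2 (1.05 equiv), MeCN, 25 °C
Reagents that add atoms: none
Why: Saegusa–Ito oxidation, in which the divalent palladium enolate formed at C1 can only lose the C2 hydrogen, so the enone is regenerated with C2 carrying a methyl group, while the trisubstituted prenyl alkene is a poor ligand and should not interfere.

Step 4
Reactants: 6 (S)-3-methyl-4-(3-methylbut-2-enyl)cyclohex-2-en-1-one; 7 1-bromo-3-methylbut-2-ene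
Product: 8 3-methyl-4,6-bis(3-methylbut-2-enyl)cyclohex-2-en-1-one (ring C4 as in 6; both epimers at ring C6, the C5 of the target)
Conditions: LDA (LiN(iPr)2), THF, −78 °C; then 7, −78 → −20 °C
Reagents that add atoms: none
Why: Kinetic deprotonation of the enone at the alpha-prime carbon C5 gives the cross-conjugated dienolate, which is C-alkylated by the allylic bromide in an SN2 reaction; the C5 configuration is irrelevant because C5 is enolised again in step 5.

Step 5
Reactants: 8 3-methyl-4,6-bis(3-methylbut-2-enyl)cyclohex-2-en-1-one; 9 (tert-butyldimethylsilyloxy)acetaldehyde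
Product: 10 6-[2-(tert-butyldimethylsilyloxy)-1-hydroxyethyl]-3-methyl-4,6-bis(3-methylbut-2-enyl)cyclohex-2-en-1-one (hydroxyethyl arm trans to the prenyl group on ring C4; both carbinol epimers)
Conditions: LDA (LiN(iPr)2), THF, −78 °C; then 9, −78 °C; AcOH quench at −78 °C
Reagents that add atoms: none
Why: Aldol addition of the fully substituted C5 lithium dienolate builds the quaternary carbon, the aldehyde approaching the face opposite the C3 prenyl group (pseudoaxial next to the C2 methyl to avoid allylic strain), so that the two-carbon arm ends trans and the C5 prenyl group cis to the C3 prenyl group; the cold acidic quench prevents retro-aldol.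

Step 6
Reactants: 10 6-[2-(tert-butyldimethylsilyloxy)-1-hydroxyethyl]-3-methyl-4,6-bis(3-methylbut-2-enyl)cyclohex-2-en-1-one
Product: 11 6-[(tert-butyldimethylsilyloxy)acetyl]-3-methyl-4,6-bis(3-methylbut-2-enyl)cyclohex-2-en-1-one (acyl arm trans to the prenyl group on ring C4)
Conditions: DMP, pyridine, CH2Cl2, 0 → 25 °C
Reagents that add atoms: none
Why: Dess–Martin oxidation of the secondary carbinol to the C6 ketone under buffered conditions that leave the silyl ether, the enone and both alkenes untouched; C5 is quaternary and cannot epimerise.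

Step 7
Reactants: 11 6-[(tert-butyldimethylsilyloxy)acetyl]-3-methyl-4,6-bis(3-methylbut-2-enyl)cyclohex-2-en-1-one; 12 2-methylpropanal
Product: 13 2-[(tert-butyldimethylsilyloxy)acetyl]-6-(1-hydroxy-2-methylpropyl)-5,5-dimethyl-2,4-bis(3-methylbut-2-enyl)cyclohexan-1-one (acyl arm trans to the C4 prenyl group; mixture at ring C6 and at the carbinol carbon)
Conditions: Me2CuLi (from MeLi, CuI), Et2O, −40 → 0 °C; then 12, −78 °C; AcOH quench at −78 °C
Reagents that add atoms: lithium dimethylcuprate, [Li+].C[Cu-]C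
Why: Tandem conjugate addition–aldol, in which the cuprate adds the second methyl to the beta carbon C2 and generates the C1=C8 enolate (the only one possible, C5 being quaternary), which is trapped at C1 by isobutyraldehyde; the new centres at C1 and the carbinol carbon are removed in step 8.

Step 8
Reactants: 13 2-[(tert-butyldimethylsilyloxy)acetyl]-6-(1-hydroxy-2-methylpropyl)-5,5-dimethyl-2,4-bis(3-methylbut-2-enyl)cyclohexan-1-one
Product: 14 2-[(tert-butyldimethylsilyloxy)acetyl]-5,5-dimethyl-2,4-bis(3-methylbut-2-enyl)-6-(2-methylpropanoyl)cyclohexan-1-one (enolised 1,3-diketone, drawn as the ring enol)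
Conditions: DMP, pyridine, CH2Cl2, 25 °C
Reagents that add atoms: none
Why: Dess–Martin oxidation of the beta-hydroxy ketone gives the 2-acylcyclohexanone, which rests as its hydrogen-bonded enol and is not oxidised further.

Step 9
Reactants: 14 2-[(tert-butyldimethylsilyloxy)acetyl]-5,5-dimethyl-2,4-bis(3-methylbut-2-enyl)-6-(2-methylpropanoyl)cyclohexan-1-one
Product: 15 2-(hydroxyacetyl)-5,5-dimethyl-2,4-bis(3-methylbut-2-enyl)-6-(2-methylpropanoyl)cyclohexan-1-one (enol form)
Conditions: HF·pyridine, pyridine, THF, 0 → 25 °C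
Reagents that add atoms: none
Why: Fluoride cleavage of the primary silyl ether under weakly acidic, buffered conditions, which avoid the alkoxide-triggered acyl transfer that a basic fluoride source could start in this triketone.

Step 10
Reactants: 15 2-(hydroxyacetyl)-5,5-dimethyl-2,4-bis(3-methylbut-2-enyl)-6-(2-methylpropanoyl)cyclohexan-1-one
Product: 17 7-exo-hydroxy-2,2-dimethyl-3,5-bis(3-methylbut-2-enyl)-1-(2-methylpropanoyl)bicyclo[3.2.1]octane-6,8-dione (C3 prenyl equatorial), via glyoxal 16 (not isolated)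
Conditions: DMP (1.05 equiv), CH2Cl2, 0 °C; then PPTS (10 mol%), 25 °C
Reagents that add atoms: none
Why: The periodinane oxidises the primary ketol to the glyoxal 16 (one equivalent only, so that the hindered secondary carbinol formed afterwards is not oxidised), and under the acetic acid released plus PPTS the 2-isobutyryl ketone reacts through its exocyclic enol C1=C9(OH), C1 adding to the activated aldehyde carbon C7 to form the C1–C7 bond. The closest known reaction type is the acid-mediated intramolecular aldol addition of enolised 1,3-diketones and beta-keto esters to tethered aldehydes, which is established for bridged bicyclic ketols. The five-membered ring C1–C7–C6–C5–C8 closes in the 5-(enolexo)-exo-trig mode across the cyclohexanone ring and completes the bicyclo[3.2.1]octane. C1 is set by C5, because the glyoxaloyl arm is axial on C5 and can reach only the axial face of C1, which leaves the isobutyryl group equatorial; the C7 carbinol should equilibrate under these reversible conditions to the exo epimer drawn, and its configuration is erased in step 16. Attack on the aldehyde and not on the C6 ketone, and by carbon and not by oxygen, follows from ring size, the alternatives being a four-membered ring or a reversible hemiacetal. Releasing the aldehyde by oxidation keeps the medium only weakly acidic, so that neither prenyl group is protonated and the ene reaction of the C5 prenyl group with the glyoxal should stay slow.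

Step 11
Reactants: 17 7-exo-hydroxy-2,2-dimethyl-3,5-bis(3-methylbut-2-enyl)-1-(2-methylpropanoyl)bicyclo[3.2.1]octane-6,8-dione
Product: 18 2,2-dimethyl-3,5-bis(3-methylbut-2-enyl)-1-(2-methylpropanoyl)-7-exo-(triethylsilyloxy)bicyclo[3.2.1]octane-6,8-dione
Conditions: TESOTf, 2,6-lutidine, CH2Cl2, −78 °C
Reagents that add atoms: triethylsilyl trifluoromethanesulfonate, CC[Si](CC)(CC)OS(=O)(=O)C(F)(F)F
Why: Silylation of the hindered secondary carbinol with a silyl triflate and a weak non-nucleophilic base blocks base-induced retro-aldol cleavage of C1–C7 in the following steps and leaves the C7 configuration untouched.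

Step 12
Reactants: 18 2,2-dimethyl-3,5-bis(3-methylbut-2-enyl)-1-(2-methylpropanoyl)-7-exo-(triethylsilyloxy)bicyclo[3.2.1]octane-6,8-dione; 19 1,3-dithiane
Product: 20 6-exo-(1,3-dithian-2-yl)-6-endo-hydroxy-2,2-dimethyl-3,5-bis(3-methylbut-2-enyl)-1-(2-methylpropanoyl)-7-exo-(triethylsilyloxy)bicyclo[3.2.1]octan-8-one
Conditions: 19, nBuLi, THF, −30 °C; then 18, −78 °C; AcOH quench at −78 °C
Reagents that add atoms: none
Why: Corey–Seebach addition of 2-lithio-1,3-dithiane (formyl anion equivalent) to the alpha-silyloxy cyclopentanone carbonyl C6, the most electrophilic and least shielded ketone (C8 lies between two quaternary carbons, C9 between a quaternary carbon and an isopropyl group), from the exo face syn to the C8 bridge because the endo face is screened by the C2–C3–C4 bridge and its axial C3 hydrogen, which sets C6 with the hydroxyl endo as in the target.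

Step 13
Reactants: 20 6-exo-(1,3-dithian-2-yl)-6-endo-hydroxy-2,2-dimethyl-3,5-bis(3-methylbut-2-enyl)-1-(2-methylpropanoyl)-7-exo-(triethylsilyloxy)bicyclo[3.2.1]octan-8-one
Product: 21 6-endo-hydroxy-2,2-dimethyl-3,5-bis(3-methylbut-2-enyl)-1-(2-methylpropanoyl)-8-oxo-7-exo-(triethylsilyloxy)bicyclo[3.2.1]octane-6-exo-carbaldehyde
Conditions: MeI, CaCO3, MeCN/H2O (9:1), 40 °C
Reagents that add atoms: water, O
Why: Alkylative hydrolysis of the dithioacetal (S-methylation, then attack of water) under carbonate buffering, conditions that leave trisubstituted alkenes, the silyl ether and the ketones untouched.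

Step 14
Reactants: 21 6-endo-hydroxy-2,2-dimethyl-3,5-bis(3-methylbut-2-enyl)-1-(2-methylpropanoyl)-8-oxo-7-exo-(triethylsilyloxy)bicyclo[3.2.1]octane-6-exo-carbaldehyde; 22 2-methyl-2-(trimethylsilyloxy)but-3-yne
Product: 23 6-endo-hydroxy-6-exo-[1-hydroxy-4-methyl-4-(trimethylsilyloxy)pent-2-ynyl]-2,2-dimethyl-3,5-bis(3-methylbut-2-enyl)-1-(2-methylpropanoyl)-7-exo-(triethylsilyloxy)bicyclo[3.2.1]octan-8-one (both C1' epimers)
Conditions: 22, nBuLi, THF, −78 °C; then 21, −78 °C; AcOH quench at −78 °C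
Reagents that add atoms: none
Why: Addition of the lithium acetylide to the aldehyde, far more electrophilic than the hindered ketones, at −78 °C with a cold quench so that the C6 alkoxide does not fragment; the new carbinol centre at C1' is oxidised away in step 16.

Step 15
Reactants: 23 6-endo-hydroxy-6-exo-[1-hydroxy-4-methyl-4-(trimethylsilyloxy)pent-2-ynyl]-2,2-dimethyl-3,5-bis(3-methylbut-2-enyl)-1-(2-methylpropanoyl)-7-exo-(triethylsilyloxy)bicyclo[3.2.1]octan-8-one
Product: 24 6-exo-(1,4-dihydroxy-4-methylpent-2-ynyl)-6-endo,7-exo-dihydroxy-2,2-dimethyl-3,5-bis(3-methylbut-2-enyl)-1-(2-methylpropanoyl)bicyclo[3.2.1]octan-8-one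
Conditions: HF·pyridine, pyridine, THF, 0 → 25 °C
Reagents that add atoms: none
Why: Fluoride cleavage of both silyl ethers (triethylsilyl at C7, trimethylsilyl at C4') under buffered acidic conditions that cannot trigger retro-aldol cleavage.

Step 16
Reactants: 24 6-exo-(1,4-dihydroxy-4-methylpent-2-ynyl)-6-endo,7-exo-dihydroxy-2,2-dimethyl-3,5-bis(3-methylbut-2-enyl)-1-(2-methylpropanoyl)bicyclo[3.2.1]octan-8-one
Product: 25 6-endo-hydroxy-6-exo-(4-hydroxy-4-methylpent-2-ynoyl)-2,2-dimethyl-3,5-bis(3-methylbut-2-enyl)-1-(2-methylpropanoyl)bicyclo[3.2.1]octane-7,8-dione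
Conditions: IBX, DMSO, 25 → 40 °C
Reagents that add atoms: none
Why: IBX oxidation of the two secondary carbinols (C7 and propargylic C1') to ketones; this pentavalent iodine reagent in DMSO converts 1,2-diols into ketols without cleaving the C–C bond, and the tertiary alcohols at C6 and C4' are inert.

Step 17
Reactants: 25 6-endo-hydroxy-6-exo-(4-hydroxy-4-methylpent-2-ynoyl)-2,2-dimethyl-3,5-bis(3-methylbut-2-enyl)-1-(2-methylpropanoyl)bicyclo[3.2.1]octane-7,8-dione
Product: 26 6-endo-hydroxy-6-exo-[(Z)-4-hydroxy-4-methylpent-2-enoyl]-2,2-dimethyl-3,5-bis(3-methylbut-2-enyl)-1-(2-methylpropanoyl)bicyclo[3.2.1]octane-7,8-dione (CNP0190794.1)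
Conditions: H2 (1 atm), Pd/CaCO3 poisoned with Pb(OAc)2, EtOAc, 0 °C
Reagents that add atoms: none
Why: Lindlar semihydrogenation, in which syn delivery of hydrogen on the poisoned palladium surface gives the Z enone and the trisubstituted prenyl alkenes are not reduced.

**Compound list**

1 | 5-methylhex-4-enal | CC(C)=CCCC=O | starting material
2 | but-3-en-2-one | CC(=O)C=C | starting material
3 | (S)-2-(3-methylbut-2-enyl)-5-oxohexanal | CC(C)=CC[C@@H](C=O)CCC(C)=O | intermediate
4 | (S)-4-(3-methylbut-2-enyl)cyclohex-2-en-1-one | CC(C)=CC[C@@H]1CCC(=O)C=C1 | intermediate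
5 | trimethyl{[3-methyl-4-(3-methylbut-2-enyl)cyclohex-1-en-1-yl]oxy}silane (prenyl-bearing carbon as in 4) | CC(C)=CC[C@@H]1CCC(O[Si](C)(C)C)=CC1C | intermediate
6 | (S)-3-methyl-4-(3-methylbut-2-enyl)cyclohex-2-en-1-one | CC(C)=CC[C@@H]1CCC(=O)C=C1C | intermediate
7 | 1-bromo-3-methylbut-2-ene | CC(C)=CCBr | starting material
8 | 3-methyl-4,6-bis(3-methylbut-2-enyl)cyclohex-2-en-1-one (ring C4 as in 6) | CC(C)=CC[C@@H]1CC(CC=C(C)C)C(=O)C=C1C | intermediate
9 | (tert-butyldimethylsilyloxy)acetaldehyde | CC(C)(C)[Si](C)(C)OCC=O | starting material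
10 | 6-[2-(tert-butyldimethylsilyloxy)-1-hydroxyethyl]-3-methyl-4,6-bis(3-methylbut-2-enyl)cyclohex-2-en-1-one (arm trans to the C4 prenyl group) | CC(C)=CC[C@@H]1C[C@@](CC=C(C)C)(C(O)CO[Si](C)(C)C(C)(C)C)C(=O)C=C1C | intermediate
11 | 6-[(tert-butyldimethylsilyloxy)acetyl]-3-methyl-4,6-bis(3-methylbut-2-enyl)cyclohex-2-en-1-one | CC(C)=CC[C@@H]1C[C@@](CC=C(C)C)(C(=O)CO[Si](C)(C)C(C)(C)C)C(=O)C=C1C | intermediate
12 | 2-methylpropanal | CC(C)C=O | starting material
13 | 2-[(tert-butyldimethylsilyloxy)acetyl]-6-(1-hydroxy-2-methylpropyl)-5,5-dimethyl-2,4-bis(3-methylbut-2-enyl)cyclohexan-1-one | CC(C)=CC[C@@H]1C[C@@](CC=C(C)C)(C(=O)CO[Si](C)(C)C(C)(C)C)C(=O)C(C(O)C(C)C)C1(C)C | intermediate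
14 | 2-[(tert-butyldimethylsilyloxy)acetyl]-5,5-dimethyl-2,4-bis(3-methylbut-2-enyl)-6-(2-methylpropanoyl)cyclohexan-1-one (ring enol) | CC(C)=CC[C@@H]1C[C@@](CC=C(C)C)(C(=O)CO[Si](C)(C)C(C)(C)C)C(O)=C(C(=O)C(C)C)C1(C)C | intermediate
15 | 2-(hydroxyacetyl)-5,5-dimethyl-2,4-bis(3-methylbut-2-enyl)-6-(2-methylpropanoyl)cyclohexan-1-one (ring enol) | CC(C)=CC[C@@H]1C[C@@](CC=C(C)C)(C(=O)CO)C(O)=C(C(=O)C(C)C)C1(C)C | intermediate
16 | C5 glyoxaloyl 2-isobutyrylcyclohexanone: 2-(oxoacetyl)-5,5-dimethyl-2,4-bis(3-methylbut-2-enyl)-6-(2-methylpropanoyl)cyclohexan-1-one (ring enol) | CC(C)=CC[C@@H]1C[C@@](CC=C(C)C)(C(=O)C=O)C(O)=C(C(=O)C(C)C)C1(C)C | intermediate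
17 | 7-exo-hydroxy-2,2-dimethyl-3,5-bis(3-methylbut-2-enyl)-1-(2-methylpropanoyl)bicyclo[3.2.1]octane-6,8-dione | CC(C)=CC[C@@H]1C[C@]2(CC=C(C)C)C(=O)[C@@](C(=O)C(C)C)([C@@H](O)C2=O)C1(C)C | intermediate
18 | 7-exo-triethylsilyl ether of 17 | CC(C)=CC[C@@H]1C[C@]2(CC=C(C)C)C(=O)[C@@](C(=O)C(C)C)([C@@H](O[Si](CC)(CC)CC)C2=O)C1(C)C | intermediate
19 | 1,3-dithiane | C1CSCSC1 | starting material
20 | 6-exo-(1,3-dithian-2-yl)-6-endo-hydroxy-7-exo-(triethylsilyloxy) adduct | CC(C)=CC[C@@H]1C[C@]2(CC=C(C)C)C(=O)[C@@](C(=O)C(C)C)([C@@H](O[Si](CC)(CC)CC)[C@@]2(O)C3SCCCS3)C1(C)C | intermediate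
21 | 6-endo-hydroxy-6-exo-carbaldehyde (7-exo-triethylsilyloxy) | CC(C)=CC[C@@H]1C[C@]2(CC=C(C)C)C(=O)[C@@](C(=O)C(C)C)([C@@H](O[Si](CC)(CC)CC)[C@@]2(O)C=O)C1(C)C | intermediate
22 | 2-methyl-2-(trimethylsilyloxy)but-3-yne | C#CC(C)(C)O[Si](C)(C)C | starting material
23 | propargylic alcohol: 6-exo-[1-hydroxy-4-methyl-4-(trimethylsilyloxy)pent-2-ynyl] adduct of 21 | CC(C)=CC[C@@H]1C[C@]2(CC=C(C)C)C(=O)[C@@](C(=O)C(C)C)([C@@H](O[Si](CC)(CC)CC)[C@@]2(O)C(O)C#CC(C)(C)O[Si](C)(C)C)C1(C)C | intermediate
24 | tetraol: 6-exo-(1,4-dihydroxy-4-methylpent-2-ynyl)-6-endo,7-exo-dihydroxy-2,2-dimethyl-3,5-bis(3-methylbut-2-enyl)-1-(2-methylpropanoyl)bicyclo[3.2.1]octan-8-one | CC(C)=CC[C@@H]1C[C@]2(CC=C(C)C)C(=O)[C@@](C(=O)C(C)C)([C@@H](O)[C@@]2(O)C(O)C#CC(C)(C)O)C1(C)C | intermediate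
25 | ynone: 6-endo-hydroxy-6-exo-(4-hydroxy-4-methylpent-2-ynoyl)-2,2-dimethyl-3,5-bis(3-methylbut-2-enyl)-1-(2-methylpropanoyl)bicyclo[3.2.1]octane-7,8-dione | CC(C)=CC[C@@H]1C[C@]2(CC=C(C)C)C(=O)[C@@](C(=O)C(C)C)(C(=O)[C@@]2(O)C(=O)C#CC(C)(C)O)C1(C)C | intermediate
26 | CNP0190794.1: 6-endo-hydroxy-6-exo-[(Z)-4-hydroxy-4-methylpent-2-enoyl]-2,2-dimethyl-3,5-bis(3-methylbut-2-enyl)-1-(2-methylpropanoyl)bicyclo[3.2.1]octane-7,8-dione | CC(C)=CC[C@@H]1C[C@]2(CC=C(C)C)C(=O)[C@@](C(=O)C(C)C)(C(=O)[C@@]2(O)C(=O)/C=C\C(C)(C)O)C1(C)C | target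

**Step count and risks**

Total step count: 17. Longest linear sequence: 17 steps (1 and 2 to 26).

Risk 1 (step 10). The glyoxal may be consumed before C1 adds, by ene reaction with the geminal C5 prenyl group or by further oxidation of the new carbinol, or the closure may stall at the cyclic hemiacetal. The fallback carries the C5 substituent as an allyl group, a poor ene donor that also tolerates stronger acid. It sets out from 6, which is alkylated with allyl bromide in place of 7 to give the C5-allyl enone F1. The chemistry of steps 5 to 9 should then give in turn the aldol F2, the diketone F3, the conjugate addition–aldol product F4, the enolised silyloxy triketone F5 and the ketol F6. Oxidation and acid-mediated closure as in step 10 (CSA may replace PPTS) gives the C5-allyl bicyclic ketol F7. Cross-metathesis of F7 with 2-methylbut-2-ene (second-generation Grubbs catalyst, (H2IMes)(PCy3)Cl2Ru=CHPh, CH2Cl2, 40 °C) converts allyl into prenyl and comes back to the route at 17.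

Risk 2 (step 12). The basic dithiane anion may enolise the C6 ketone toward C7 in place of adding, or facial selectivity may be eroded by the neighbouring exo silyloxy group. The fallback sets out from 18 and uses a less basic hydroxymethyl anion equivalent. Addition of (iPrO)Me2SiCH2MgCl with CeCl3 (THF, −78 → 0 °C) should give the silylmethyl carbinol F8. Tamao oxidation (H2O2, KF, KHCO3, THF/MeOH) gives the diol F9. Parikh–Doering oxidation of the primary alcohol (SO3·pyridine, DMSO, iPr2NEt, 0 °C) comes back to the route at 21.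

Risk 3 (step 7). Conjugate addition to the hindered beta,beta-disubstituted enone may be slow, and proton transfer or retro-aldol may erode the one-pot trapping at the neopentyl carbon C1. The fallback sets out from 11 and separates the two events. TMSCl-accelerated cuprate addition (Me2CuLi, TMSCl, THF, −78 °C) gives the isolable C1=C8 trimethylsilyl enol ether F10. Mukaiyama aldol addition of F10 to 12 (BF3·OEt2, CH2Cl2, −78 °C) comes back to the route at 13.

Further compounds
F1 | step 10 | C5-allyl enone: 3-methyl-4-(3-methylbut-2-enyl)-6-(prop-2-enyl)cyclohex-2-en-1-one | CC(C)=CC[C@@H]1CC(CC=C)C(=O)C=C1C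
F2 | step 10 | aldol: 6-[2-(tert-butyldimethylsilyloxy)-1-hydroxyethyl]-3-methyl-4-(3-methylbut-2-enyl)-6-(prop-2-enyl)cyclohex-2-en-1-one | CC(C)=CC[C@@H]1C[C@@](CC=C)(C(O)CO[Si](C)(C)C(C)(C)C)C(=O)C=C1C
F3 | step 10 | diketone: 6-[(tert-butyldimethylsilyloxy)acetyl]-3-methyl-4-(3-methylbut-2-enyl)-6-(prop-2-enyl)cyclohex-2-en-1-one | CC(C)=CC[C@@H]1C[C@@](CC=C)(C(=O)CO[Si](C)(C)C(C)(C)C)C(=O)C=C1C
F4 | step 10 | conjugate addition–aldol product: 2-[(tert-butyldimethylsilyloxy)acetyl]-6-(1-hydroxy-2-methylpropyl)-5,5-dimethyl-4-(3-methylbut-2-enyl)-2-(prop-2-enyl)cyclohexan-1-one | CC(C)=CC[C@@H]1C[C@@](CC=C)(C(=O)CO[Si](C)(C)C(C)(C)C)C(=O)C(C(O)C(C)C)C1(C)C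
F5 | step 10 | enolised silyloxy triketone: 2-[(tert-butyldimethylsilyloxy)acetyl]-5,5-dimethyl-4-(3-methylbut-2-enyl)-6-(2-methylpropanoyl)-2-(prop-2-enyl)cyclohexan-1-one | CC(C)=CC[C@@H]1C[C@@](CC=C)(C(=O)CO[Si](C)(C)C(C)(C)C)C(O)=C(C(=O)C(C)C)C1(C)C
F6 | step 10 | ketol: 2-(hydroxyacetyl)-5,5-dimethyl-4-(3-methylbut-2-enyl)-6-(2-methylpropanoyl)-2-(prop-2-enyl)cyclohexan-1-one | CC(C)=CC[C@@H]1C[C@@](CC=C)(C(=O)CO)C(O)=C(C(=O)C(C)C)C1(C)C
F7 | step 10 | C5-allyl bicyclic ketol: 7-exo-hydroxy-2,2-dimethyl-3-(3-methylbut-2-enyl)-1-(2-methylpropanoyl)-5-(prop-2-enyl)bicyclo[3.2.1]octane-6,8-dione | CC(C)=CC[C@@H]1C[C@]2(CC=C)C(=O)[C@@](C(=O)C(C)C)([C@@H](O)C2=O)C1(C)C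
F8 | step 12 | silylmethyl carbinol: 6-endo-hydroxy-6-exo-{[dimethyl(propan-2-yloxy)silyl]methyl}-7-exo-(triethylsilyloxy) adduct of 18 | CC(C)=CC[C@@H]1C[C@]2(CC=C(C)C)C(=O)[C@@](C(=O)C(C)C)([C@@H](O[Si](CC)(CC)CC)[C@@]2(O)C[Si](C)(C)OC(C)C)C1(C)C
F9 | step 12 | diol: 6-endo-hydroxy-6-exo-(hydroxymethyl)-7-exo-(triethylsilyloxy) compound | CC(C)=CC[C@@H]1C[C@]2(CC=C(C)C)C(=O)[C@@](C(=O)C(C)C)([C@@H](O[Si](CC)(CC)CC)[C@@]2(O)CO)C1(C)C
F10 | step 7 | C1=C8 trimethylsilyl enol ether: tert-butyldimethylsilyloxymethyl [3,3-dimethyl-1,5-bis(3-methylbut-2-enyl)-2-(trimethylsilyloxy)cyclohex-2-enyl] ketone (ring locants of the ketone-bearing carbon as 1) | CC(C)=CC[C@@H]1C[C@@](CC=C(C)C)(C(=O)CO[Si](C)(C)C(C)(C)C)C(O[Si](C)(C)C)=CC1(C)C
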